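**Strategy**

- Two cuts are made. The furan ring of the benzofuran (O1–C2 and C3–C3a) is opened to a terminal alkyne and 2,4-dihydroxy-5-iodoacetophenone. The bond between the carbinol carbon and the chain CH2 is then cut to a chromen-6-yl carbamate and a homopropargyl pinacol boronic ester.
- The enabling feature is the carbinol carbon: it carries OH, CH3, C6 of the chromene ring and the chain CH2, so it is the oxidised form of a tertiary benzylic C–B centre. One CH2 separates it from the methine, whose other neighbour, C2 of the benzofuran, can travel as an alkyne carbon.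
- Forward: the chromene bicycle is bought intact and taken to an (S)-benzylic carbamate, and a chiral-pool hydroxy ester is taken to a silylalkyne boronic ester. The two are joined at the quaternary carbon–CH2 bond by lithiation–borylation, the C–B bond is oxidised and the alkyne freed, and the furan ring is closed last by Sonogashira coupling–cyclisation.
- Stereochemistry: the carbinol centre originates in a catalyst-controlled transfer hydrogenation of encecalin and is passed on stereospecifically, (S)-carbamate to (R)-carbinol. The (S)-methine comes unchanged from methyl (S)-3-hydroxy-2-methylpropanoate.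

Key step: step 11

Remark: the target is read from its SMILES as (R) at the carbinol carbon and (S) at the methine carbon; compounds 1, 6 and 22 are taken as purchasable.

**Route**

Step 1
Reactants: 1 precocene 1 (7-methoxy-2,2-dimethyl-2H-chromene)
Product: 2 encecalin (1-(7-methoxy-2,2-dimethyl-2H-chromen-6-yl)ethan-1-one)
Conditions: Ac2O, ZnCl2, CH2Cl2, −10 to 0 °C
Reagents that add atoms: acetic anhydride, CC(=O)OC(C)=O
Why: Friedel–Crafts acylation should go to C6, which is para to the ring oxygen, ortho to the methoxy group and less crowded than C8, while the mild Lewis acid and an anhydride that releases no HCl spare the acid-sensitive C3=C4 alkene.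

Step 2
Reactants: 2 encecalin
Product: 3 (S)-encecalol ((1S)-1-(7-methoxy-2,2-dimethyl-2H-chromen-6-yl)ethan-1-ol)
Conditions: RuCl[(S,S)-TsDPEN](p-cymene) (1 mol %), HCO2Na, H2O/MeOH, 40 °C; neutral work-up
Reagents that add atoms: none
Why: Noyori-type asymmetric transfer hydrogenation of an aryl methyl ketone, in which the (S,S)-diamine ligand directs hydride to the face that gives the (S)-1-arylethanol, and the formate salt medium stays non-acidic so that the easily ionised benzylic alcohol keeps its configuration.

Step 3
Reactants: 3 (S)-encecalol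
Product: 5 (1S)-1-(7-methoxy-2,2-dimethyl-2H-chromen-6-yl)ethyl N,N-diisopropylcarbamate, via sodium alkoxide 4 (not isolated)
Conditions: NaH, THF, 0 °C; then i-Pr2NCOCl, 0 to 50 °C
Reagents that add atoms: N,N-diisopropylcarbamoyl chloride, CC(C)N(C(C)C)C(=O)Cl
Why: O-acylation of the preformed alkoxide by a carbamoyl chloride runs under purely basic conditions, breaks no bond at the stereocenter and installs the group that later directs lithiation and serves as the leaving group.

Step 4
Reactants: 6 methyl (S)-3-hydroxy-2-methylpropanoate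
Product: 7 methyl (S)-3-[(tert-butyldimethylsilyl)oxy]-2-methylpropanoate
Conditions: TBSCl, imidazole, CH2Cl2, 0 °C to rt
Reagents that add atoms: tert-butyldimethylsilyl chloride, CC(C)(C)[Si](C)(C)Cl
Why: imidazole-mediated silylation of a primary alcohol is routine and leaves the α-stereocenter of the ester untouched.

Step 5
Reactants: 7 methyl (S)-3-[(tert-butyldimethylsilyl)oxy]-2-methylpropanoate
Product: 8 (S)-3-[(tert-butyldimethylsilyl)oxy]-2-methylpropanal
Conditions: i-Bu2AlH, CH2Cl2, −78 °C; aq potassium sodium tartrate
Reagents that add atoms: none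
Why: partial reduction of the ester stops at the tetrahedral aluminium hemiacetal, which is stable at −78 °C and collapses to the aldehyde only on work-up, and the α-stereocenter is kept by using the crude aldehyde at once without chromatography.

Step 6
Reactants: 8 (S)-3-[(tert-butyldimethylsilyl)oxy]-2-methylpropanal
Product: 9 (R)-tert-butyl[(4,4-dibromo-2-methylbut-3-en-1-yl)oxy]dimethylsilane
Conditions: CBr4, PPh3, Zn, CH2Cl2, rt; then 8, 0 °C to rt
Reagents that add atoms: carbon tetrabromide, BrC(Br)(Br)Br
Why: Corey–Fuchs dibromoolefination, a Wittig-type reaction of preformed Ph3P=CBr2, is neutral and fast enough that the α-branched aldehyde should not epimerise, the descriptor changing from S to R only through the priority rules.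

Step 7
Reactants: 9 (R)-tert-butyl[(4,4-dibromo-2-methylbut-3-en-1-yl)oxy]dimethylsilane
Product: 11 (R)-tert-butyldimethyl{[2-methyl-4-(trimethylsilyl)but-3-yn-1-yl]oxy}silane, via lithium acetylide 10 (not isolated)
Conditions: n-BuLi (2.1 equiv), THF, −78 °C; then TMSCl, −78 °C to rt
Reagents that add atoms: chlorotrimethylsilane, C[Si](C)(C)Cl
Why: in the second stage of the Corey–Fuchs sequence bromine–lithium exchange, loss of LiBr with a 1,2-shift and deprotonation give the lithium acetylide, which is silylated on carbon without involving the stereocenter.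

Step 8
Reactants: 11 (R)-tert-butyldimethyl{[2-methyl-4-(trimethylsilyl)but-3-yn-1-yl]oxy}silane
Product: 12 (R)-2-methyl-4-(trimethylsilyl)but-3-yn-1-ol
Conditions: (±)-camphor-10-sulfonic acid (catalytic), MeOH/CH2Cl2, 0 °C to rt
Reagents that add atoms: none
Why: acid-catalysed methanolysis cleaves the Si–O bond of the primary silyl ether, whereas the C(sp)–SiMe3 bond needs base or fluoride and should stay.

Step 9
Reactants: 12 (R)-2-methyl-4-(trimethylsilyl)but-3-yn-1-ol
Product: 13 (R)-(4-iodo-3-methylbut-1-yn-1-yl)trimethylsilane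
Conditions: I2, PPh3, imidazole, CH2Cl2, 0 °C to rt
Reagents that add atoms: iodine, II
Why: in the Appel reaction iodide displaces the alkoxyphosphonium group at the primary carbon in an SN2 step that does not touch the neighbouring stereocenter.

Step 10
Reactants: 13 (R)-(4-iodo-3-methylbut-1-yn-1-yl)trimethylsilane
Product: 16 4,4,5,5-tetramethyl-2-[(2S)-2-methyl-4-(trimethylsilyl)but-3-yn-1-yl]-1,3,2-dioxaborolane, via alkyllithium 14 (not isolated), via lithium isopropoxyborate 15 (not isolated)
Conditions: t-BuLi (2.1 equiv), Et2O/pentane, −78 °C; then 2-isopropoxy-4,4,5,5-tetramethyl-1,3,2-dioxaborolane, −78 °C to rt; H2O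
Reagents that add atoms: 2-isopropoxy-4,4,5,5-tetramethyl-1,3,2-dioxaborolane, CC(C)OB1OC(C)(C)C(C)(C)O1
Why: iodine–lithium exchange at a primary carbon is fast and irreversible with two equivalents of t-BuLi at −78 °C, and the alkyllithium adds to boron to give a tetracoordinate borate that sheds isopropoxide (standard borylation of an organolithium), the silylated alkyne offering no acidic hydrogen and the stereocenter staying out of the reaction.

Step 11
Reactants: 5 (1S)-1-(7-methoxy-2,2-dimethyl-2H-chromen-6-yl)ethyl N,N-diisopropylcarbamate; 16 4,4,5,5-tetramethyl-2-[(2S)-2-methyl-4-(trimethylsilyl)but-3-yn-1-yl]-1,3,2-dioxaborolane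
Product: 19 2-[(2S,4S)-2-(7-methoxy-2,2-dimethyl-2H-chromen-6-yl)-4-methyl-6-(trimethylsilyl)hex-5-yn-2-yl]-4,4,5,5-tetramethyl-1,3,2-dioxaborolane, via lithiated carbamate 17 (not isolated), via boronate complex 18 (not isolated)
Conditions: 5 (1.2 equiv), s-BuLi (1.15 equiv), Et2O, −78 °C; then 16 (1.0 equiv) in Et2O, −78 °C; then MgBr2 in MeOH, −78 °C to rt
Reagents that add atoms: none
Why: The carbamate carbonyl binds s-BuLi and directs removal of the benzylic hydrogen to give the α-oxygenated benzyllithium 17, which holds its configuration at −78 °C and attacks the boron of the unhindered primary pinacol ester with retention to give boronate 18; on warming, the homopropargyl CH2 migrates from boron to carbon antiperiplanar to the departing carbamate, which forms the bond between the fully substituted benzylic carbon and the chain CH2. The closest known reaction type is the lithiation–borylation of enantioenriched secondary benzylic N,N-dialkylcarbamates with primary alkyl pinacol boronic esters, a Matteson-type 1,2-metallate rearrangement. No ring is closed in this step. The new fully substituted stereocenter is controlled by the substrate: the (S) configuration of 5 set in step 2 is passed on by retention in the borylation and inversion in the migration, so that the chain CH2 formally stands where the benzylic hydrogen stood and boron where the carbamate oxygen stood, while the (S)-methine of 16 is a spectator. The step needs benzylic lithiation in preference to lithiation of C8–H between the two ring oxygens or carbolithiation of the C3=C4 alkene, which the complex-induced proximity effect of the carbamate at −78 °C secures, and it needs boronate formation that does not revert, which MgBr2 in MeOH secures by speeding the migration and protonating any benzyllithium released; the electron-rich dioxygenated aryl ring helps the carbamate leave and the silylated alkyne offers no acidic or electrophilic site.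

Step 12
Reactants: 19 2-[(2S,4S)-2-(7-methoxy-2,2-dimethyl-2H-chromen-6-yl)-4-methyl-6-(trimethylsilyl)hex-5-yn-2-yl]-4,4,5,5-tetramethyl-1,3,2-dioxaborolane
Product: 21 (2R,4S)-2-(7-methoxy-2,2-dimethyl-2H-chromen-6-yl)-4-methylhex-5-yn-2-ol, via silyl alkynyl carbinol 20 (not isolated)
Conditions: 2 M aq NaOH, 30% aq H2O2, THF, 0 °C to rt; then MeOH, K2CO3, rt, same flask; chromatography on Et3N-deactivated silica
Reagents that add atoms: hydrogen peroxide, OO
Why: hydroperoxide adds to boron and the benzylic carbon migrates to oxygen with retention (standard boronic ester oxidation), base-mediated protodesilylation of the alkynylsilane then frees the terminal alkyne, the electron-rich chromene alkene is inert to nucleophilic peroxide, and the absence of acid protects the ionisable carbinol.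

Step 13
Reactants: 22 2,4-dihydroxyacetophenone
Product: 23 2,4-dihydroxy-5-iodoacetophenone (1-(2,4-dihydroxy-5-iodophenyl)ethan-1-one)
Conditions: ICl, AcOH, rt; recrystallisation
Reagents that add atoms: iodine monochloride, ClI
Why: electrophilic aromatic iodination is expected to go mainly to C5, which is para to the 2-hydroxyl, ortho to the 4-hydroxyl and less hindered than C3 between the two hydroxyls, and any 3-iodo isomer is removed by crystallisation.

Step 14
Reactants: 21 (2R,4S)-2-(7-methoxy-2,2-dimethyl-2H-chromen-6-yl)-4-methylhex-5-yn-2-ol; 23 2,4-dihydroxy-5-iodoacetophenone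
Product: 25 1-{6-hydroxy-2-[(2S,4R)-4-hydroxy-4-(7-methoxy-2,2-dimethyl-2H-chromen-6-yl)pentan-2-yl]-1-benzofuran-5-yl}ethan-1-one, via alkynylphenol 24 (not isolated)
Conditions: PdCl2(PPh3)2 (5 mol %), CuI (10 mol %), Et3N, DMF, 60 °C
Reagents that add atoms: none
Why: Sonogashira coupling at the C–I bond gives the o-alkynylphenol, whose C4 phenoxide adds to the metal-activated alkyne in a 5-endo-dig closure of the furan ring (the known coupling–heteroannulation of o-iodophenols), the acidic and well-placed phenol outcompeting the hindered tertiary hydroxyl, the 2-hydroxyl being held in a hydrogen bond to the acetyl group and neither stereocenter being touched.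

**Compound list**

1 | precocene 1 (7-methoxy-2,2-dimethyl-2H-chromene) | COc1ccc2c(c1)OC(C)(C)C=C2 | starting material
2 | encecalin (1-(7-methoxy-2,2-dimethyl-2H-chromen-6-yl)ethan-1-one) | COc1cc2c(cc1C(C)=O)C=CC(C)(C)O2 | intermediate
3 | (S)-encecalol ((1S)-1-(7-methoxy-2,2-dimethyl-2H-chromen-6-yl)ethan-1-ol) | COc1cc2c(cc1[C@H](C)O)C=CC(C)(C)O2 | intermediate
4 | sodium alkoxide of 3 (sodium (S)-encecalolate) | [Na+].COc1cc2c(cc1[C@H](C)[O-])C=CC(C)(C)O2 | intermediate
5 | (1S)-1-(7-methoxy-2,2-dimethyl-2H-chromen-6-yl)ethyl N,N-diisopropylcarbamate | COc1cc2c(cc1[C@H](C)OC(=O)N(C(C)C)C(C)C)C=CC(C)(C)O2 | intermediate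
6 | methyl (S)-3-hydroxy-2-methylpropanoate | COC(=O)[C@@H](C)CO | starting material
7 | methyl (S)-3-[(tert-butyldimethylsilyl)oxy]-2-methylpropanoate | COC(=O)[C@@H](C)CO[Si](C)(C)C(C)(C)C | intermediate
8 | (S)-3-[(tert-butyldimethylsilyl)oxy]-2-methylpropanal | O=C[C@@H](C)CO[Si](C)(C)C(C)(C)C | intermediate
9 | (R)-tert-butyl[(4,4-dibromo-2-methylbut-3-en-1-yl)oxy]dimethylsilane | BrC(Br)=C[C@@H](C)CO[Si](C)(C)C(C)(C)C | intermediate
10 | lithium acetylide, {(3R)-4-[(tert-butyldimethylsilyl)oxy]-3-methylbut-1-yn-1-yl}lithium | [Li]C#C[C@@H](C)CO[Si](C)(C)C(C)(C)C | intermediate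
11 | (R)-tert-butyldimethyl{[2-methyl-4-(trimethylsilyl)but-3-yn-1-yl]oxy}silane | C[Si](C)(C)C#C[C@@H](C)CO[Si](C)(C)C(C)(C)C | intermediate
12 | (R)-2-methyl-4-(trimethylsilyl)but-3-yn-1-ol | OC[C@H](C)C#C[Si](C)(C)C | intermediate
13 | (R)-(4-iodo-3-methylbut-1-yn-1-yl)trimethylsilane | IC[C@H](C)C#C[Si](C)(C)C | intermediate
14 | alkyllithium, [(2S)-2-methyl-4-(trimethylsilyl)but-3-yn-1-yl]lithium | [Li]C[C@H](C)C#C[Si](C)(C)C | intermediate
15 | lithium isopropoxyborate, the adduct of 14 with the isopropoxy dioxaborolane ((S)-methine) | [Li+].CC(C)O[B-]1(C[C@H](C)C#C[Si](C)(C)C)OC(C)(C)C(C)(C)O1 | intermediate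
16 | 4,4,5,5-tetramethyl-2-[(2S)-2-methyl-4-(trimethylsilyl)but-3-yn-1-yl]-1,3,2-dioxaborolane | CC1(C)OB(C[C@H](C)C#C[Si](C)(C)C)OC1(C)C | intermediate
17 | lithiated carbamate, 5 with lithium in place of the benzylic hydrogen in the same spatial position ((S) at the benzylic carbon) | COc1cc2c(cc1[C@]([Li])(C)OC(=O)N(C(C)C)C(C)C)C=CC(C)(C)O2 | intermediate
18 | boronate complex, the lithium salt of the adduct of 17 with 16 at boron (benzylic carbon S, methine S) | [Li+].COc1cc2c(cc1[C@]([B-]3(C[C@H](C)C#C[Si](C)(C)C)OC(C)(C)C(C)(C)O3)(C)OC(=O)N(C(C)C)C(C)C)C=CC(C)(C)O2 | intermediate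
19 | 2-[(2S,4S)-2-(7-methoxy-2,2-dimethyl-2H-chromen-6-yl)-4-methyl-6-(trimethylsilyl)hex-5-yn-2-yl]-4,4,5,5-tetramethyl-1,3,2-dioxaborolane | COc1cc2c(cc1[C@](C)(B3OC(C)(C)C(C)(C)O3)C[C@H](C)C#C[Si](C)(C)C)C=CC(C)(C)O2 | intermediate
20 | silyl alkynyl carbinol, (2R,4S)-2-(7-methoxy-2,2-dimethyl-2H-chromen-6-yl)-4-methyl-6-(trimethylsilyl)hex-5-yn-2-ol | COc1cc2c(cc1[C@](C)(O)C[C@H](C)C#C[Si](C)(C)C)C=CC(C)(C)O2 | intermediate
21 | (2R,4S)-2-(7-methoxy-2,2-dimethyl-2H-chromen-6-yl)-4-methylhex-5-yn-2-ol | COc1cc2c(cc1[C@](C)(O)C[C@H](C)C#C)C=CC(C)(C)O2 | intermediate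
22 | 2,4-dihydroxyacetophenone | CC(=O)c1ccc(O)cc1O | starting material
23 | 2,4-dihydroxy-5-iodoacetophenone | CC(=O)c1cc(I)c(O)cc1O | intermediate
24 | alkynylphenol, 1-(2,4-dihydroxy-5-{(3S,5R)-5-hydroxy-5-(7-methoxy-2,2-dimethyl-2H-chromen-6-yl)-3-methylhex-1-yn-1-yl}phenyl)ethan-1-one | COc1cc2c(cc1[C@](C)(O)C[C@H](C)C#Cc1cc(C(C)=O)c(O)cc1O)C=CC(C)(C)O2 | intermediate
25 | 1-{6-hydroxy-2-[(2S,4R)-4-hydroxy-4-(7-methoxy-2,2-dimethyl-2H-chromen-6-yl)pentan-2-yl]-1-benzofuran-5-yl}ethan-1-one (CNP0233723.2) | COc1cc2c(cc1[C@](C)(O)C[C@H](C)c1cc3cc(C(C)=O)c(O)cc3o1)C=CC(C)(C)O2 | target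

**Step count and risks**

Total step count: 14. Longest linear sequence: 10 steps (from 6 through steps 4 to 12 and step 14 to 25).

Steps most likely to fail:

Step 11. With so electron-rich a benzyllithium, boronate formation may be reversible and erode the transfer of configuration. Lithiation may also stray to the aromatic C8–H position, or the crowded boronate may not rearrange. The fallback sets out from iodide 13 and ketone 2. Alkyllithium 14 is generated as in step 10 (t-BuLi, Et2O, −78 °C) and transmetallated with anhydrous CeCl3 in THF to dichloro[(2R)-2-methyl-4-(trimethylsilyl)but-3-yn-1-yl]cerium F1. This should add to the enolisable ketone 2 at −78 °C without facial control, giving 20 together with its carbinol epimer (2S,4S)-2-(7-methoxy-2,2-dimethyl-2H-chromen-6-yl)-4-methyl-6-(trimethylsilyl)hex-5-yn-2-ol F2. The two are diastereomers and should be separable by chromatography on base-washed silica. Carbinol 20 is then desilylated with K2CO3 in MeOH and the route is rejoined at 21.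

Step 14. The free tertiary hydroxyl may add to the alkyne in a 5-exo-dig sense in competition with the phenol, the coupling may stall before ring closure, or the alkyne may homocouple. The fallback sets out from 21. The tertiary hydroxyl is masked with TESOTf and 2,6-lutidine in CH2Cl2 at −78 °C to give the triethylsilyl ether of the alkynol F3. The same coupling–cyclisation with 23 should then give the triethylsilyl ether of the target F4, and n-Bu4NF in THF removes the silyl group, which returns the route at 25.

Step 1. Under Lewis-acidic acylation the acid-sensitive C3=C4 alkene may oligomerise or add acid, and acylation may not stop cleanly at C6. The fallback sets out from 1. Vilsmeier–Haack formylation (POCl3, DMF, 0 °C to rt; aq NaOAc) should give 7-methoxy-2,2-dimethyl-2H-chromene-6-carbaldehyde F5. Addition of MeMgBr in THF at 0 °C then gives racemic encecalol F6, and MnO2 in CH2Cl2 oxidises it to 2, where the route is rejoined.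

**Further compounds**

F1 | step 11 | dichloro[(2R)-2-methyl-4-(trimethylsilyl)but-3-yn-1-yl]cerium | Cl[Ce](Cl)C[C@H](C)C#C[Si](C)(C)C
F2 | step 11 | (2S,4S)-2-(7-methoxy-2,2-dimethyl-2H-chromen-6-yl)-4-methyl-6-(trimethylsilyl)hex-5-yn-2-ol | COc1cc2c(cc1[C@@](C)(O)C[C@H](C)C#C[Si](C)(C)C)C=CC(C)(C)O2
F3 | step 14 | triethylsilyl ether of the alkynol, triethyl{[(2R,4S)-2-(7-methoxy-2,2-dimethyl-2H-chromen-6-yl)-4-methylhex-5-yn-2-yl]oxy}silane | COc1cc2c(cc1[C@](C)(O[Si](CC)(CC)CC)C[C@H](C)C#C)C=CC(C)(C)O2
F4 | step 14 | triethylsilyl ether of the target, 1-{6-hydroxy-2-[(2S,4R)-4-(7-methoxy-2,2-dimethyl-2H-chromen-6-yl)-4-[(triethylsilyl)oxy]pentan-2-yl]-1-benzofuran-5-yl}ethan-1-one | COc1cc2c(cc1[C@](C)(O[Si](CC)(CC)CC)C[C@H](C)c1cc3cc(C(C)=O)c(O)cc3o1)C=CC(C)(C)O2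
F5 | step 1 | 7-methoxy-2,2-dimethyl-2H-chromene-6-carbaldehyde | COc1cc2c(cc1C=O)C=CC(C)(C)O2
F6 | step 1 | racemic encecalol, 1-(7-methoxy-2,2-dimethyl-2H-chromen-6-yl)ethan-1-ol | COc1cc2c(cc1C(C)O)C=CC(C)(C)O2
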